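**Retrosynthetic overview**
1. Locants: the flavanone half is ring A (benzo), ring C (O1, C2, C3, C4) and ring B (C1'–C6'). The flavone half is ring D (benzo, C5''–C8''), ring E (pyranone, O1''–C4'') and ring F (anisyl).
2. The last C–C disconnection is C1' (ring B)–C2 (ring C). It is made by an enantioselective rhodium-catalysed 1,4-addition of a ring-B boronic acid, already carrying the whole flavone half, to a 2-unsubstituted 5-benzyloxy-7-methoxychromone. This one step joins the halves, turns the flat pyranone into ring C of the flavanone and sets C2, the only stereocentre.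
3. Enabling feature: C2 is bound to O1 and lies β to the C4 carbonyl, so its dehydro form (C2=C3 of a chromone, only H on C2) is a planar prochiral acceptor. The rival enone C2''=C3'' of ring E is blocked by ring F. C1' is para to O4' and meta to the biaryl bond, so it is open for boron and for the metal.
4. The boronic acid goes back to a C3'–C8'' Suzuki–Miyaura bond between an 8-iodoflavone and 2-benzyloxy-5-chlorophenylboronic acid. The chloride is a silent handle exchanged for boron afterwards.
5. Ring order: rings A and D both come from one mono-benzylated acetophenone. Ring C (as chromone, one-carbon insertion) and ring E (aldol, oxidative cyclisation) are closed separately, and then ring B is attached. No ring is closed after the union, and three benzyl ethers leave in one neutral hydrogenolysis.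

Key step: step 8

Assumption: the C3'–C8'' biaryl axis carries no descriptor in the target and is taken as configurationally labile at ambient temperature, so C2 is the only stereo-element to control.

**Step 1**
Reactants: 1 2',6'-dihydroxy-4'-methoxyacetophenone
Product: 2 1-[2-(benzyloxy)-6-hydroxy-4-methoxyphenyl]ethan-1-one
Conditions: BnBr (1.05 equiv), K2CO3 (1.1 equiv), acetone, reflux
Reagents that add atoms: benzyl bromide, BrCc1ccccc1
Why: Williamson ether synthesis on a symmetrical diol should stop after one alkylation, because the remaining hydroxyl is locked in a hydrogen bond to the acetyl carbonyl and is far less nucleophilic.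

**Step 2**
Reactants: 2 1-[2-(benzyloxy)-6-hydroxy-4-methoxyphenyl]ethan-1-one
Product: 4 5-(benzyloxy)-7-methoxy-4H-chromen-4-one, via enaminone 3 (not isolated)
Conditions: Me2NCH(OMe)2, toluene, 100 °C; evaporate; AcOH, 90 °C
Reagents that add atoms: N,N-dimethylformamide dimethyl acetal, COC(OC)N(C)C
Why: Enaminone formation at the acetyl CH3, then acid-induced 6-endo-trig addition of the phenol to the β-carbon with loss of dimethylamine, is the standard one-carbon chromone synthesis and leaves C2 unsubstituted as the key step requires.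

**Step 3**
Reactants: 2 1-[2-(benzyloxy)-6-hydroxy-4-methoxyphenyl]ethan-1-one; 5 4-methoxybenzaldehyde
Product: 6 (E)-1-[2-(benzyloxy)-6-hydroxy-4-methoxyphenyl]-3-(4-methoxyphenyl)prop-2-en-1-one
Conditions: KOH (50% aq.), EtOH, rt
Reagents that add atoms: none
Why: Claisen–Schmidt condensation of an o-hydroxyacetophenone with a non-enolisable aldehyde should give the (E)-chalcone under thermodynamic control.

**Step 4**
Reactants: 6 (E)-1-[2-(benzyloxy)-6-hydroxy-4-methoxyphenyl]-3-(4-methoxyphenyl)prop-2-en-1-one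
Product: 7 5-(benzyloxy)-7-methoxy-2-(4-methoxyphenyl)-4H-chromen-4-one
Conditions: I2 (10 mol%), DMSO, 120 °C
Reagents that add atoms: none
Why: Iodine-catalysed oxidative cyclisation of a 2'-hydroxychalcone (6-endo oxa-Michael closure of ring E, α-iodination, loss of HI, DMSO as terminal oxidant) is the standard flavone synthesis, and benzyl aryl ethers are known to tolerate it.

**Step 5**
Reactants: 7 5-(benzyloxy)-7-methoxy-2-(4-methoxyphenyl)-4H-chromen-4-one
Product: 8 5-(benzyloxy)-8-iodo-7-methoxy-2-(4-methoxyphenyl)-4H-chromen-4-one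
Conditions: NIS (1.05 equiv), TFA (30 mol%), MeCN, 0 °C to rt, dark
Reagents that add atoms: N-iodosuccinimide, O=C1CCC(=O)N1I
Why: Electrophilic aromatic iodination should go to ring D, the only ring with two meta-related alkoxy donors, and there to C8'' (flanked by OMe and the ring oxygen) rather than C6'' (squeezed between OMe and the bulky benzyloxy group), in line with the known C8 preference of 5,7-dialkoxyflavones.

**Step 6**
Reactants: 8 5-(benzyloxy)-8-iodo-7-methoxy-2-(4-methoxyphenyl)-4H-chromen-4-one; 9 [2-(benzyloxy)-5-chlorophenyl]boronic acid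
Product: 10 5-(benzyloxy)-8-[2-(benzyloxy)-5-chlorophenyl]-7-methoxy-2-(4-methoxyphenyl)-4H-chromen-4-one
Conditions: Pd(PPh3)4 (5 mol%), K2CO3, DME/H2O 4:1, 85 °C
Reagents that add atoms: none
Why: Suzuki–Miyaura coupling of 8-iodoflavones with ortho-alkoxyarylboronic acids has close precedent, and with PPh3 as ligand zerovalent palladium should insert only into the C–I bond, so the aryl chloride is carried through untouched.

**Step 7**
Reactants: 10 5-(benzyloxy)-8-[2-(benzyloxy)-5-chlorophenyl]-7-methoxy-2-(4-methoxyphenyl)-4H-chromen-4-one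
Product: 12 {4-(benzyloxy)-3-[5-(benzyloxy)-7-methoxy-2-(4-methoxyphenyl)-4-oxo-4H-chromen-8-yl]phenyl}boronic acid, via pinacol boronate 11 (not isolated)
Conditions: B2pin2, Pd2(dba)3 (2 mol%), XPhos (8 mol%), KOAc, 1,4-dioxane, 100 °C; then THF/H2O, NaIO4, NH4OAc, rt
Reagents that add atoms: bis(pinacolato)diboron, CC1(C)OB(OC1(C)C)B1OC(C)(C)C(C)(C)O1; water, O
Why: Miyaura borylation of an electron-rich aryl chloride is enabled by the bulky dialkylbiarylphosphine, KOAc is too weak a base to start Suzuki homocoupling, and periodate glycol cleavage of pinacol in the same flask should free the boronic acid needed for fast transmetalation to rhodium.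

**Step 8**
Reactants: 12 {4-(benzyloxy)-3-[5-(benzyloxy)-7-methoxy-2-(4-methoxyphenyl)-4-oxo-4H-chromen-8-yl]phenyl}boronic acid; 4 5-(benzyloxy)-7-methoxy-4H-chromen-4-one
Product: 13 (2S)-5-(benzyloxy)-2-{4-(benzyloxy)-3-[5-(benzyloxy)-7-methoxy-2-(4-methoxyphenyl)-4-oxo-4H-chromen-8-yl]phenyl}-7-methoxy-2,3-dihydro-4H-chromen-4-one
Conditions: 12 (1.0 equiv), 4 (1.5 equiv), [RhCl(C2H4)2]2 (2.5 mol%), (S)-2,2'-bis[bis(3,4,5-trifluorophenyl)phosphino]-6,6'-dimethoxy-1,1'-biphenyl [(S)-MeO-F12-BIPHEP, 5.5 mol%], aq. KOH (10 mol%), H2O (2 equiv), toluene, 30 °C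
Reagents that add atoms: none
Why: This is a Hayashi–Miyaura asymmetric 1,4-addition, a reaction type with close precedent for arylboronic acids and 2-unsubstituted 4-chromones (5,7-dioxygenated ones included) giving flavanones: transmetalation from boron to the hydroxo complex of monovalent rhodium binds ring B to the metal through C1', the C2=C3 bond of 4 inserts into the Rh–C1' bond, and water protonates the resulting oxa-π-allyl rhodium enolate at C3 and returns Rh–OH. No ring is closed; the pre-formed pyranone is only saturated at C2–C3, so the step delivers the finished ring C and the whole carbon skeleton at once. The single new stereocentre C2 is set in the insertion by the (S)-configured biaryl diphosphine, whose P-aryl groups leave room for the benzo part of 4 in one orientation only, so ring B should be delivered to the Re face of C2 (O1 > C3 > H) to give 2S, the same spatial sense this ligand family shows with cyclic enones. The step needs chemoselectivity between two enones, and substitution secures it: C2 of 4 bears only H while C2'' of ring E bears ring F, β,β-disubstituted enones do not insert under such mild conditions, and both ketones are shielded from 1,2-addition by peri benzyloxy groups. Boron sits para to O4' and meta to the biaryl bond, so the flavone does not crowd the metal, the electron-poor ligand should speed insertion into the electron-rich chromone enough to outrun protodeboronation, and the cheap partner 4 is used in excess. Nearly neutral toluene at ambient temperature and the capped O5 and O4' positions should suppress retro-oxa-Michael opening, so C2 should not racemise.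

**Step 9**
Reactants: 13 (2S)-5-(benzyloxy)-2-{4-(benzyloxy)-3-[5-(benzyloxy)-7-methoxy-2-(4-methoxyphenyl)-4-oxo-4H-chromen-8-yl]phenyl}-7-methoxy-2,3-dihydro-4H-chromen-4-one
Product: 14 target
Conditions: H2 (1 atm), 10% Pd/C, EtOAc/THF 1:1, rt, stopped after uptake of 3 equiv
Reagents that add atoms: none
Why: Catalytic hydrogenolysis should cleave the three primary benzyl aryl ethers much faster than it touches the secondary benzylic C2–O1 bond, the C2''=C3'' bond or the ketones, and the absence of acid and base leaves the base-labile C2 stereocentre intact.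

**Compound list**
1 | 2',6'-dihydroxy-4'-methoxyacetophenone | CC(=O)c1c(O)cc(OC)cc1O | starting material
2 | 1-[2-(benzyloxy)-6-hydroxy-4-methoxyphenyl]ethan-1-one | CC(=O)c1c(O)cc(OC)cc1OCc1ccccc1 | intermediate
3 | (E)-1-[2-(benzyloxy)-6-hydroxy-4-methoxyphenyl]-3-(dimethylamino)prop-2-en-1-one (not isolated) | CN(C)/C=C/C(=O)c1c(O)cc(OC)cc1OCc1ccccc1 | intermediate
4 | 5-(benzyloxy)-7-methoxy-4H-chromen-4-one | COc1cc(OCc2ccccc2)c2c(=O)ccoc2c1 | intermediate
5 | 4-methoxybenzaldehyde | COc1ccc(C=O)cc1 | starting material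
6 | (E)-1-[2-(benzyloxy)-6-hydroxy-4-methoxyphenyl]-3-(4-methoxyphenyl)prop-2-en-1-one | COc1ccc(/C=C/C(=O)c2c(O)cc(OC)cc2OCc2ccccc2)cc1 | intermediate
7 | 5-(benzyloxy)-7-methoxy-2-(4-methoxyphenyl)-4H-chromen-4-one | COc1ccc(-c2cc(=O)c3c(OCc4ccccc4)cc(OC)cc3o2)cc1 | intermediate
8 | 5-(benzyloxy)-8-iodo-7-methoxy-2-(4-methoxyphenyl)-4H-chromen-4-one | COc1ccc(-c2cc(=O)c3c(OCc4ccccc4)cc(OC)c(I)c3o2)cc1 | intermediate
9 | [2-(benzyloxy)-5-chlorophenyl]boronic acid | OB(O)c1cc(Cl)ccc1OCc1ccccc1 | starting material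
10 | 5-(benzyloxy)-8-[2-(benzyloxy)-5-chlorophenyl]-7-methoxy-2-(4-methoxyphenyl)-4H-chromen-4-one | COc1ccc(-c2cc(=O)c3c(OCc4ccccc4)cc(OC)c(-c4cc(Cl)ccc4OCc4ccccc4)c3o2)cc1 | intermediate
11 | 5-(benzyloxy)-8-[2-(benzyloxy)-5-(4,4,5,5-tetramethyl-1,3,2-dioxaborolan-2-yl)phenyl]-7-methoxy-2-(4-methoxyphenyl)-4H-chromen-4-one (not isolated) | COc1ccc(-c2cc(=O)c3c(OCc4ccccc4)cc(OC)c(-c4cc(B5OC(C)(C)C(C)(C)O5)ccc4OCc4ccccc4)c3o2)cc1 | intermediate
12 | {4-(benzyloxy)-3-[5-(benzyloxy)-7-methoxy-2-(4-methoxyphenyl)-4-oxo-4H-chromen-8-yl]phenyl}boronic acid | COc1ccc(-c2cc(=O)c3c(OCc4ccccc4)cc(OC)c(-c4cc(B(O)O)ccc4OCc4ccccc4)c3o2)cc1 | intermediate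
13 | (2S)-5-(benzyloxy)-2-{4-(benzyloxy)-3-[5-(benzyloxy)-7-methoxy-2-(4-methoxyphenyl)-4-oxo-4H-chromen-8-yl]phenyl}-7-methoxy-2,3-dihydro-4H-chromen-4-one | COc1ccc(-c2cc(=O)c3c(OCc4ccccc4)cc(OC)c(-c4cc([C@@H]5CC(=O)c6c(OCc7ccccc7)cc(OC)cc6O5)ccc4OCc4ccccc4)c3o2)cc1 | intermediate
14 | (2S)-5-hydroxy-2-{4-hydroxy-3-[5-hydroxy-7-methoxy-2-(4-methoxyphenyl)-4-oxo-4H-chromen-8-yl]phenyl}-7-methoxy-2,3-dihydro-4H-chromen-4-one | COc1ccc(-c2cc(=O)c3c(O)cc(OC)c(-c4cc([C@@H]5CC(=O)c6c(O)cc(OC)cc6O5)ccc4O)c3o2)cc1 | target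

**Step count**
Total steps: 9. Longest linear sequence: 8 (steps 1, 3, 4, 5, 6, 7, 8, 9 from compound 1).

**Steps most likely to fail**

**Step 8.** Insertion into the electron-rich 5,7-dioxygenated chromone may be slower than protodeboronation of the valuable boronic acid. Facial discrimination may also be eroded by the remote bulk of the flavone.
- The fallback sets out from 8 and 2 and comes back at 13. The C1'–C2 bond is bought in as an aryl aldehyde, and ring C is closed at O1–C2 instead.
- Purchased 4-(benzyloxy)-3-bromobenzaldehyde (O=Cc1ccc(OCc2ccccc2)c(Br)c1) is borylated (B2pin2, PdCl2(dppf), KOAc, dioxane, 90 °C) to 4-(benzyloxy)-3-(4,4,5,5-tetramethyl-1,3,2-dioxaborolan-2-yl)benzaldehyde F1.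
- Suzuki–Miyaura coupling of this with 8 (Pd(PPh3)4, K2CO3, DME/H2O) gives the biaryl aldehyde F2.
- Claisen–Schmidt condensation with 2 (KOH, EtOH/THF, rt) gives the 2'-hydroxychalcone F3.
- NaOAc in hot EtOH closes ring C by 6-endo-trig oxa-Michael addition to the racemic flavanone F4.
- Preparative chromatography on a chiral stationary phase (cellulose tris(3,5-dimethylphenylcarbamate)) separates 13 from its (2R)-enantiomer F5, which the same NaOAc equilibration returns to F4 for recycling.

**Step 6.** Oxidative addition at the C8''–I bond, flanked by the methoxy group and the ring oxygen, may be slow. Hydrodeiodination of the iodide and protodeboronation of the ortho-alkoxy boronic acid could then take over.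
- The fallback sets out from 8 and comes back at 10 by reversing the polarity of the coupling.
- Purchased 4-chloro-2-iodophenol (Oc1ccc(Cl)cc1I) is benzylated (BnBr, K2CO3, acetone) to 1-(benzyloxy)-4-chloro-2-iodobenzene F6.
- Compound 8 is converted by Miyaura borylation (B2pin2, PdCl2(dppf), KOAc, DMSO, 80 °C) into the flavone 8-pinacolboronate F7.
- Suzuki–Miyaura coupling of the two (Pd(PPh3)4, K2CO3, DME/H2O, 85 °C) then relies on the unhindered C–I bond of the small partner for fast oxidative addition, with the C–Cl bond again left alone.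

**Step 5.** Iodination may spread over C8'', C6'' and C3'', or run on to di-iodination.
- The fallback sets out from 2 and comes back at 8 by placing iodine before ring E exists.
- Compound 2 is iodinated ortho to its free chelated hydroxyl (I2, HIO3, aq. EtOH) to 1-[6-(benzyloxy)-2-hydroxy-3-iodo-4-methoxyphenyl]ethan-1-one F8.
- Claisen–Schmidt condensation with 5 gives the 3'-iodochalcone F9, and I2/DMSO closes ring E.
- Since O1'' comes from that hydroxyl, the neighbouring iodine ends at C8'' by construction.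

**Further compounds**
F1 | step 8 | 4-(benzyloxy)-3-(4,4,5,5-tetramethyl-1,3,2-dioxaborolan-2-yl)benzaldehyde | O=Cc1ccc(OCc2ccccc2)c(B2OC(C)(C)C(C)(C)O2)c1
F2 | step 8 | 4-(benzyloxy)-3-[5-(benzyloxy)-7-methoxy-2-(4-methoxyphenyl)-4-oxo-4H-chromen-8-yl]benzaldehyde | COc1ccc(-c2cc(=O)c3c(OCc4ccccc4)cc(OC)c(-c4cc(C=O)ccc4OCc4ccccc4)c3o2)cc1
F3 | step 8 | 5-(benzyloxy)-8-{2-(benzyloxy)-5-[(E)-3-[2-(benzyloxy)-6-hydroxy-4-methoxyphenyl]-3-oxoprop-1-en-1-yl]phenyl}-7-methoxy-2-(4-methoxyphenyl)-4H-chromen-4-one | COc1ccc(-c2cc(=O)c3c(OCc4ccccc4)cc(OC)c(-c4cc(/C=C/C(=O)c5c(O)cc(OC)cc5OCc5ccccc5)ccc4OCc4ccccc4)c3o2)cc1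
F4 | step 8 | racemic form of 13 | COc1ccc(-c2cc(=O)c3c(OCc4ccccc4)cc(OC)c(-c4cc(C5CC(=O)c6c(OCc7ccccc7)cc(OC)cc6O5)ccc4OCc4ccccc4)c3o2)cc1
F5 | step 8 | (2R)-enantiomer of 13 | COc1ccc(-c2cc(=O)c3c(OCc4ccccc4)cc(OC)c(-c4cc([C@H]5CC(=O)c6c(OCc7ccccc7)cc(OC)cc6O5)ccc4OCc4ccccc4)c3o2)cc1
F6 | step 6 | 1-(benzyloxy)-4-chloro-2-iodobenzene | Clc1ccc(OCc2ccccc2)c(I)c1
F7 | step 6 | 5-(benzyloxy)-7-methoxy-2-(4-methoxyphenyl)-8-(4,4,5,5-tetramethyl-1,3,2-dioxaborolan-2-yl)-4H-chromen-4-one | COc1ccc(-c2cc(=O)c3c(OCc4ccccc4)cc(OC)c(B4OC(C)(C)C(C)(C)O4)c3o2)cc1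
F8 | step 5 | 1-[6-(benzyloxy)-2-hydroxy-3-iodo-4-methoxyphenyl]ethan-1-one | CC(=O)c1c(O)c(I)c(OC)cc1OCc1ccccc1
F9 | step 5 | (E)-1-[6-(benzyloxy)-2-hydroxy-3-iodo-4-methoxyphenyl]-3-(4-methoxyphenyl)prop-2-en-1-one | COc1ccc(/C=C/C(=O)c2c(O)c(I)c(OC)cc2OCc2ccccc2)cc1
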